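The route rests on opening the pyran ring of the 2H-chromene (O1, C2, C3, C4, C4a, C8a) at O1–C2 and at C3=C4: the quaternary C2 is treated as the β-carbon of an enal and C4 as the formyl carbon of a salicylaldehyde. A chiral secondary amine joins a 3-bromo-6-hydroxybenzaldehyde bearing two MOM ethers and an E-enal in a domino oxa-Michael/aldol condensation that closes this ring, forms both bonds and sets (S)-C2 in one operation; the surplus formyl group on C3 is later excised as CO. The enal carries the complete side chain with its tertiary alcohol silylated, so that the C8a phenol is the only free hydroxyl; the C6 bromine later becomes the cinnamoyl ketone.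

Key step: step 9

Assumption on the sense of induction: the usual shielding model for 2-(diarylsilyloxymethyl)pyrrolidine iminium ions (E-iminium, s-trans, attack anti to the CAr2OSi group) pairs the (R)-amine and the E-enal with (S)-C2. If the sense proves opposite, the (S)-amine is used in step 9 and nothing else changes.

Remark on the design: a free tertiary hydroxyl in the enal could add to the same β-carbon under iminium activation (6-exo-trig, giving a tetrahydropyran) and would later consume organolithium. It is therefore carried as a triethylsilyl (TES) ether from step 8 to step 14. The enal is made geometrically pure from geranyl acetate, because dehydrogenation of a saturated aldehyde would give an E/Z mixture. MOM = methoxymethyl.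

Step 1
Reactants: 1 2,5-dihydroxybenzaldehyde
Product: 2 2,5-bis(methoxymethoxy)benzaldehyde
Conditions: MOMCl (2.5 equiv), i-Pr2NEt (3 equiv), CH2Cl2, 0 °C → rt
Reagents that add atoms: chloromethyl methyl ether, COCCl
Why: Base-mediated O-alkylation of both phenols by the reactive α-chloro ether (Williamson-type etherification) should give the bis-acetal and leave the aldehyde untouched.

Step 2
Reactants: 2 2,5-bis(methoxymethoxy)benzaldehyde
Product: 4 2,5-bis(methoxymethoxy)phenol, via 2,5-bis(methoxymethoxy)phenyl formate 3 (not isolated)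
Conditions: mCPBA, CH2Cl2, 0 °C → rt; then K2CO3 (cat.), MeOH, rt
Reagents that add atoms: 3-chloroperoxybenzoic acid, O=C(OO)c1cccc(Cl)c1
Why: Baeyer–Villiger oxidation with migration of the electron-rich aryl group should turn the aldehyde into the aryl formate, which base-catalysed methanolysis cleaves to the phenol.

Step 3
Reactants: 4 2,5-bis(methoxymethoxy)phenol
Product: 5 4-bromo-2,5-bis(methoxymethoxy)phenol
Conditions: NBS (1.0 equiv), MeCN, −20 → 0 °C
Reagents that add atoms: N-bromosuccinimide, O=C1CCC(=O)N1Br
Why: Electrophilic aromatic bromination should go para to the free hydroxyl, the strongest donor, at a site that is also ortho to a MOM ether and less hindered than the ortho position between two oxygens.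

Step 4
Reactants: 5 4-bromo-2,5-bis(methoxymethoxy)phenol
Product: 7 3-bromo-6-hydroxy-2,5-bis(methoxymethoxy)benzaldehyde, via salicyl alcohol 6 (not isolated)
Conditions: MgCl2 (anhydrous), Et3N, paraformaldehyde, MeCN, reflux; cold dilute citric acid work-up
Reagents that add atoms: formaldehyde (as paraformaldehyde), C=O
Why: Magnesium-phenoxide-directed ortho-formylation (Casnati–Skattebøl reaction) should hydroxymethylate the only free position ortho to the hydroxyl, and the magnesium-bound benzylic alkoxide is then oxidised in the flask by hydride transfer to a second formaldehyde.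

Step 5
Reactants: 8 geranyl acetate, (2E)-3,7-dimethylocta-2,6-dien-1-yl acetate
Product: 9 (2E)-5-(3,3-dimethyloxiran-2-yl)-3-methylpent-2-en-1-yl acetate (racemic at the oxirane CH)
Conditions: mCPBA (1.0 equiv), NaHCO3, CH2Cl2, 0 °C
Reagents that add atoms: 3-chloroperoxybenzoic acid, O=C(OO)c1cccc(Cl)c1
Why: Prilezhaev epoxidation should take the more electron-rich remote trisubstituted alkene, the 2,3-alkene being deactivated by the allylic acetate; the oxirane stereocentre forms without control and is erased in step 6.

Step 6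
Reactants: 9 (2E)-5-(3,3-dimethyloxiran-2-yl)-3-methylpent-2-en-1-yl acetate
Product: 10 (2E)-3,7-dimethyloct-2-ene-1,7-diol
Conditions: LiAlH4, THF, 0 °C → reflux; aqueous NaOH work-up
Reagents that add atoms: none
Why: Hydride should open the trisubstituted oxirane at its less substituted carbon (reductive epoxide opening) to leave the tertiary alcohol and cleave the acetate by ester reduction in the same operation, the isolated E-alkene being inert.

Step 7
Reactants: 10 (2E)-3,7-dimethyloct-2-ene-1,7-diol
Product: 11 (2E)-7-hydroxy-3,7-dimethyloct-2-enal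
Conditions: MnO2 (activated, excess), CH2Cl2, rt
Reagents that add atoms: none
Why: Heterogeneous allylic oxidation with MnO2 is selective for the primary allylic alcohol, cannot oxidise the tertiary alcohol and should keep the E geometry.

Step 8
Reactants: 11 (2E)-7-hydroxy-3,7-dimethyloct-2-enal
Product: 12 (2E)-3,7-dimethyl-7-[(triethylsilyl)oxy]oct-2-enal
Conditions: TESOTf (1.2 equiv), 2,6-lutidine, CH2Cl2, −78 °C
Reagents that add atoms: triethylsilyl trifluoromethanesulfonate, CC[Si](CC)(CC)OS(=O)(=O)C(F)(F)F
Why: Silylation of the tertiary alcohol by the silyl triflate is fast at low temperature, where the hindered weak base should not convert the enal into a silyl dienol ether.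

Step 9
Reactants: 7 3-bromo-6-hydroxy-2,5-bis(methoxymethoxy)benzaldehyde; 12 (2E)-3,7-dimethyl-7-[(triethylsilyl)oxy]oct-2-enal (1.5 equiv)
Product: 13 (2S)-6-bromo-5,8-bis(methoxymethoxy)-2-methyl-2-{4-methyl-4-[(triethylsilyl)oxy]pentyl}-2H-chromene-3-carbaldehyde
Conditions: (R)-2-[diphenyl(trimethylsilyloxy)methyl]pyrrolidine (20 mol %), 2-nitrobenzoic acid (20 mol %), 4 Å molecular sieves, toluene, 0 °C → rt, dark
Reagents that add atoms: none
Why: The amine and 12 form an iminium ion, the phenol of 7 adds to its β-carbon (O1–C2, oxa-Michael addition), the enamine so formed attacks the adjacent formyl group (C3–C4, intramolecular aldol addition), and loss of water followed by hydrolysis releases the catalyst and makes the sequence irreversible. The closest known reaction type is the diarylprolinol silyl ether-catalysed domino oxa-Michael/aldol condensation of salicylaldehydes with enals to 2H-chromene-3-carbaldehydes, used here in its demanding β,β-disubstituted variant. The pyran ring closes in the aldol event in a 6-exo-trig mode (enol-exo with respect to the enamine). C2, the only new stereocentre, is controlled by the catalyst: the diphenyl(trimethylsilyloxy)methyl group blocks one face of the s-trans E-iminium ion, so that with the (R)-amine the phenol should add to the Si face of the β-carbon, which gives (S)-C2. Chemoselectivity is secured by the substrate, since the hydroxyl flanked by the formyl group is the only free hydroxyl in either partner. The selectivity that remains at risk is the E geometry of the C2=C3 bond of 12, which must hold until the C–O bond forms and which the geometrically pure enal and the low temperature are meant to protect.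

Step 10
Reactants: 13 (2S)-6-bromo-5,8-bis(methoxymethoxy)-2-methyl-2-{4-methyl-4-[(triethylsilyl)oxy]pentyl}-2H-chromene-3-carbaldehyde
Product: 14 (2S)-6-bromo-5,8-bis(methoxymethoxy)-2-methyl-2-{4-methyl-4-[(triethylsilyl)oxy]pentyl}-2H-chromene
Conditions: RhCl(PPh3)3 (1.1 equiv), degassed toluene, 90 °C, dark
Reagents that add atoms: none
Why: In this Tsuji–Wilkinson decarbonylation the formyl C–H adds oxidatively to monovalent rhodium, CO migrates to the metal and reductive elimination leaves C3–H without moving the double bond; the aryl bromide, acetals and silyl ether are inert, and the moderate temperature and exclusion of light are chosen to keep the chromene from electrocyclic ring-opening so that C2 is retained.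

Step 11
Reactants: 15 4-hydroxycinnamic acid, (2E)-3-(4-hydroxyphenyl)prop-2-enoic acid
Product: 16 (2E)-3-(4-hydroxyphenyl)-N-methoxy-N-methylprop-2-enamide
Conditions: MeNH(OMe)·HCl, N-(3-dimethylaminopropyl)-N'-ethylcarbodiimide hydrochloride (EDC·HCl), 1-hydroxybenzotriazole (cat.), N-methylmorpholine, CH2Cl2/DMF, 0 °C → rt
Reagents that add atoms: N,O-dimethylhydroxylamine hydrochloride, CNOC.Cl
Why: In this carbodiimide-mediated amide coupling the amine should outcompete the phenol for the activated ester, and the E-alkene takes no part.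

Step 12
Reactants: 16 (2E)-3-(4-hydroxyphenyl)-N-methoxy-N-methylprop-2-enamide
Product: 17 (2E)-N-methoxy-3-[4-(methoxymethoxy)phenyl]-N-methylprop-2-enamide
Conditions: MOMCl (1.3 equiv), i-Pr2NEt, CH2Cl2, 0 °C → rt
Reagents that add atoms: chloromethyl methyl ether, COCCl
Why: Williamson-type O-alkylation of the phenol should give the MOM ether, the amide and alkene being inert to the mild base.

Step 13
Reactants: 14 (2S)-6-bromo-5,8-bis(methoxymethoxy)-2-methyl-2-{4-methyl-4-[(triethylsilyl)oxy]pentyl}-2H-chromene; 17 (2E)-N-methoxy-3-[4-(methoxymethoxy)phenyl]-N-methylprop-2-enamide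
Product: 20 (2E)-1-[(2S)-5,8-bis(methoxymethoxy)-2-methyl-2-{4-methyl-4-[(triethylsilyl)oxy]pentyl}-2H-chromen-6-yl]-3-[4-(methoxymethoxy)phenyl]prop-2-en-1-one, via aryllithium 18 (not isolated), via lithium hemiaminal alkoxide 19 (not isolated)
Conditions: n-BuLi (1.05 equiv), THF, −78 °C; then 17 (1.2 equiv), −78 → −20 °C; aqueous NH4Cl
Reagents that add atoms: none
Why: Bromine–lithium exchange is faster than any deprotonation and the ortho MOM ether stabilises the aryllithium, which should add 1,2 to the amide (Weinreb ketone synthesis) to give a chelated tetrahedral adduct (carbinol centre uncontrolled and transient) that resists over-addition and collapses to the E-enone on work-up.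

Step 14
Reactants: 20 (2E)-1-[(2S)-5,8-bis(methoxymethoxy)-2-methyl-2-{4-methyl-4-[(triethylsilyl)oxy]pentyl}-2H-chromen-6-yl]-3-[4-(methoxymethoxy)phenyl]prop-2-en-1-one
Product: 21 (2E)-1-[(2S)-5,8-dihydroxy-2-(4-hydroxy-4-methylpentyl)-2-methyl-2H-chromen-6-yl]-3-(4-hydroxyphenyl)prop-2-en-1-one (CNP0322520.1)
Conditions: 3 M aqueous HCl, MeOH/THF (degassed), rt → 40 °C, argon, dark
Reagents that add atoms: none
Why: Brønsted acid-catalysed solvolysis (acetal exchange with methanol and silyl ether hydrolysis) should unmask the three phenols and the tertiary alcohol in one operation; near room temperature the tertiary alcohol, the chromene and the E-enone should survive, and oxygen is excluded because the product is an acylhydroquinone.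

Compound list

1 | 2,5-dihydroxybenzaldehyde | O=Cc1cc(O)ccc1O | starting material
2 | 2,5-bis(methoxymethoxy)benzaldehyde | COCOc1ccc(OCOC)c(C=O)c1 | intermediate
3 | 2,5-bis(methoxymethoxy)phenyl formate | COCOc1ccc(OCOC)c(OC=O)c1 | intermediate (not isolated)
4 | 2,5-bis(methoxymethoxy)phenol | COCOc1ccc(OCOC)c(O)c1 | intermediate
5 | 4-bromo-2,5-bis(methoxymethoxy)phenol | COCOc1cc(Br)c(OCOC)cc1O | intermediate
6 | 4-bromo-2-(hydroxymethyl)-3,6-bis(methoxymethoxy)phenol (as its magnesium phenoxide) | OCc1c(O)c(OCOC)cc(Br)c1OCOC | intermediate (not isolated)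
7 | 3-bromo-6-hydroxy-2,5-bis(methoxymethoxy)benzaldehyde | O=Cc1c(O)c(OCOC)cc(Br)c1OCOC | intermediate
8 | geranyl acetate, (2E)-3,7-dimethylocta-2,6-dien-1-yl acetate | CC(C)=CCC/C(C)=C/COC(C)=O | starting material
9 | (2E)-5-(3,3-dimethyloxiran-2-yl)-3-methylpent-2-en-1-yl acetate, racemic at the oxirane CH | CC1(C)OC1CC/C(C)=C/COC(C)=O | intermediate
10 | (2E)-3,7-dimethyloct-2-ene-1,7-diol | CC(C)(O)CCC/C(C)=C/CO | intermediate
11 | (2E)-7-hydroxy-3,7-dimethyloct-2-enal | CC(C)(O)CCC/C(C)=C/C=O | intermediate
12 | (2E)-3,7-dimethyl-7-[(triethylsilyl)oxy]oct-2-enal | CC[Si](CC)(CC)OC(C)(C)CCC/C(C)=C/C=O | intermediate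
13 | (2S)-6-bromo-5,8-bis(methoxymethoxy)-2-methyl-2-{4-methyl-4-[(triethylsilyl)oxy]pentyl}-2H-chromene-3-carbaldehyde | CC[Si](CC)(CC)OC(C)(C)CCC[C@@]1(C)C(C=O)=Cc2c(OCOC)c(Br)cc(OCOC)c2O1 | intermediate
14 | (2S)-6-bromo-5,8-bis(methoxymethoxy)-2-methyl-2-{4-methyl-4-[(triethylsilyl)oxy]pentyl}-2H-chromene | CC[Si](CC)(CC)OC(C)(C)CCC[C@@]1(C)C=Cc2c(OCOC)c(Br)cc(OCOC)c2O1 | intermediate
15 | 4-hydroxycinnamic acid, (2E)-3-(4-hydroxyphenyl)prop-2-enoic acid | O=C(O)/C=C/c1ccc(O)cc1 | starting material
16 | (2E)-3-(4-hydroxyphenyl)-N-methoxy-N-methylprop-2-enamide | CON(C)C(=O)/C=C/c1ccc(O)cc1 | intermediate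
17 | (2E)-N-methoxy-3-[4-(methoxymethoxy)phenyl]-N-methylprop-2-enamide | CON(C)C(=O)/C=C/c1ccc(OCOC)cc1 | intermediate
18 | [(2S)-5,8-bis(methoxymethoxy)-2-methyl-2-{4-methyl-4-[(triethylsilyl)oxy]pentyl}-2H-chromen-6-yl]lithium | CC[Si](CC)(CC)OC(C)(C)CCC[C@@]1(C)C=Cc2c(OCOC)c([Li])cc(OCOC)c2O1 | intermediate (not isolated)
19 | lithium (2E)-1-[(2S)-5,8-bis(methoxymethoxy)-2-methyl-2-{4-methyl-4-[(triethylsilyl)oxy]pentyl}-2H-chromen-6-yl]-1-[methoxy(methyl)amino]-3-[4-(methoxymethoxy)phenyl]prop-2-en-1-olate, both epimers at the carbinol carbon | CC[Si](CC)(CC)OC(C)(C)CCC[C@@]1(C)C=Cc2c(OCOC)c(C(O[Li])(N(C)OC)/C=C/c3ccc(OCOC)cc3)cc(OCOC)c2O1 | intermediate (not isolated)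
20 | (2E)-1-[(2S)-5,8-bis(methoxymethoxy)-2-methyl-2-{4-methyl-4-[(triethylsilyl)oxy]pentyl}-2H-chromen-6-yl]-3-[4-(methoxymethoxy)phenyl]prop-2-en-1-one | CC[Si](CC)(CC)OC(C)(C)CCC[C@@]1(C)C=Cc2c(OCOC)c(C(=O)/C=C/c3ccc(OCOC)cc3)cc(OCOC)c2O1 | intermediate
21 | (2E)-1-[(2S)-5,8-dihydroxy-2-(4-hydroxy-4-methylpentyl)-2-methyl-2H-chromen-6-yl]-3-(4-hydroxyphenyl)prop-2-en-1-one | CC(C)(O)CCC[C@@]1(C)C=Cc2c(O)c(C(=O)/C=C/c3ccc(O)cc3)cc(O)c2O1 | target

Total step count: 14. Longest linear sequence: 8 steps (steps 1–4, 9, 10, 13, 14; the arm from geranyl acetate, steps 5–8, 9, 10, 13, 14, is equally long).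

Steps most likely to fail

Step 9. The hindered β,β-disubstituted iminium ion may react slowly. E/Z equilibration of the enal through the dienamine, or reversal of the oxa-Michael addition before the aldol closure, may erode facial control. Fallback: setting out from 7 and 12, the same annulation is run without asymmetric induction, with pyrrolidine and benzoic acid in toluene (or K2CO3 in 1,4-dioxane at reflux). This should give racemic 6-bromo-5,8-bis(methoxymethoxy)-2-methyl-2-{4-methyl-4-[(triethylsilyl)oxy]pentyl}-2H-chromene-3-carbaldehyde F1. Its enantiomers are separated by preparative chromatography on a cellulose tris(3,5-dimethylphenylcarbamate) stationary phase, and the (S)-enantiomer rejoins the route at 13. Stereocontrol is thus replaced by resolution.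

Step 10. CO extrusion from a hindered conjugated aldehyde may need a temperature at which reversible 6π ring-opening of the chromene to the ortho-quinone methide erodes the configuration at C2, or the reaction may stall. Fallback: setting out from 13, Baeyer–Villiger oxidation (mCPBA, NaHCO3, CH2Cl2, 0 °C) should give (2S)-6-bromo-5,8-bis(methoxymethoxy)-2-methyl-2-{4-methyl-4-[(triethylsilyl)oxy]pentyl}-2H-chromen-3-yl formate F2. Methanolysis (K2CO3, MeOH) gives the corresponding (2S)-chroman-3-one F3, and NaBH4 in MeOH gives the (2S)-chroman-3-ol F4, of which either C3 epimer serves. MsCl/Et3N gives the (2S)-chroman-3-yl methanesulfonate F5, and 1,8-diazabicyclo[5.4.0]undec-7-ene in toluene at 60 °C eliminates toward benzylic C4, the only neighbouring carbon that bears hydrogen, to return to the route at 14. The one-carbon excision then needs no rhodium and no step above 60 °C.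

Step 13. The aryllithium may add in a conjugate sense to the cinnamoyl amide, deprotonate it, or be quenched before 1,2-addition. Fallback: setting out from 14, the same bromine–lithium exchange followed by N-methoxy-N-methylacetamide should give 1-[(2S)-5,8-bis(methoxymethoxy)-2-methyl-2-{4-methyl-4-[(triethylsilyl)oxy]pentyl}-2H-chromen-6-yl]ethan-1-one F6. Claisen–Schmidt condensation of this methyl ketone with commercial 4-(methoxymethoxy)benzaldehyde (KOH, EtOH/THF, rt) forms the E-enone by aldol condensation and returns to the route at 20.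

Further compounds

F1 | step 9 | racemic 6-bromo-5,8-bis(methoxymethoxy)-2-methyl-2-{4-methyl-4-[(triethylsilyl)oxy]pentyl}-2H-chromene-3-carbaldehyde | CC[Si](CC)(CC)OC(C)(C)CCCC1(C)C(C=O)=Cc2c(OCOC)c(Br)cc(OCOC)c2O1
F2 | step 10 | (2S)-6-bromo-5,8-bis(methoxymethoxy)-2-methyl-2-{4-methyl-4-[(triethylsilyl)oxy]pentyl}-2H-chromen-3-yl formate | CC[Si](CC)(CC)OC(C)(C)CCC[C@@]1(C)C(OC=O)=Cc2c(OCOC)c(Br)cc(OCOC)c2O1
F3 | step 10 | (2S)-6-bromo-5,8-bis(methoxymethoxy)-2-methyl-2-{4-methyl-4-[(triethylsilyl)oxy]pentyl}chroman-3-one | CC[Si](CC)(CC)OC(C)(C)CCC[C@@]1(C)C(=O)Cc2c(OCOC)c(Br)cc(OCOC)c2O1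
F4 | step 10 | (2S)-6-bromo-5,8-bis(methoxymethoxy)-2-methyl-2-{4-methyl-4-[(triethylsilyl)oxy]pentyl}chroman-3-ol, either epimer at C3 | CC[Si](CC)(CC)OC(C)(C)CCC[C@@]1(C)C(O)Cc2c(OCOC)c(Br)cc(OCOC)c2O1
F5 | step 10 | (2S)-6-bromo-5,8-bis(methoxymethoxy)-2-methyl-2-{4-methyl-4-[(triethylsilyl)oxy]pentyl}chroman-3-yl methanesulfonate, either epimer at C3 | CC[Si](CC)(CC)OC(C)(C)CCC[C@@]1(C)C(OS(C)(=O)=O)Cc2c(OCOC)c(Br)cc(OCOC)c2O1
F6 | step 13 | 1-[(2S)-5,8-bis(methoxymethoxy)-2-methyl-2-{4-methyl-4-[(triethylsilyl)oxy]pentyl}-2H-chromen-6-yl]ethan-1-one | CC[Si](CC)(CC)OC(C)(C)CCC[C@@]1(C)C=Cc2c(OCOC)c(C(C)=O)cc(OCOC)c2O1
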